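## Structural features

The target 22 is a single benzene ring with four substituents in a 1,2,4,6 pattern: CO2H on C1, OH on C2, OMe on C4 and a 2-acetoxytridecyl chain (ring–CH2–CH(OAc)–C11H23) on C6, with hydrogen on C3 and C5. Its only stereocentre is the (R)-configured acetoxy carbon, one CH2 away from the ring and without a stereogenic neighbour, so the task is absolute control, best met by buying the centre and never breaking its C–O bond. The fragile parts are the secondary acetate, the hydroxyl that it masks (which would close a six-membered lactone onto the C1 carboxyl if it were set free) and the electron-rich salicylic acid, which is open to ring halogenation and to decarboxylation in hot acid. The real difficulty lies in the arene: two oxygens that must end up different, free OH beside the acid and OMe para to it, and a carboxyl wedged between the hydroxyl and the chain. Without the carboxyl carbon the ring is a 5-alkylresorcinol monomethyl ether with hydrogen on C1, C3 and C5. The key step uses exactly this pattern: C2, C3 and C4 come from a ketene carbonyl carbon and the two carbons of an alkoxyacetylene, while C5, C6 and C1 are C2, C3 and C4 of a 3-alkylcyclobutenone. The phenol left at C2 is then the handle that brings the last carbon to C1.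

## Logic of the disconnections

22 ⇒ 21 ⇒ 19 (through 20). The acid is taken back to the aldehyde level (21) and the exocyclic bond from C1 to that carbon is cut. The cut is placed there because the C2 hydroxyl of 19 can deliver a one-carbon electrophile to its own ortho position. The gain is a ring with only CH positions between its three substituents. The forward formylation must choose C1 over C3, both of which are ortho to the hydroxyl, and must spare the acetate; the oxidation must not halogenate the ring. Because the acetyl group of 22 is already present in 19, no protecting-group step follows and the secondary hydroxyl is never free beside the acid.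

19 ⇒ 11 + 14. Ring bonds C2–C3 and C4–C5 are cut and C1–C2 is opened. This is the natural cut for a 1,3,5 pattern in which OH and OMe are meta and already different. The gain is large: the arene falls to a four-membered ketone that carries the whole chain and the stereocentre, plus a two-carbon alkyne, and no selective O-methylation is needed anywhere. The forward step must join the unsubstituted carbon of 14 to the ketene carbonyl carbon, must run on heat alone, and needs 14 in excess. The acetate of 11 must not be lost by vinylogous elimination.

11 ⇒ 10 ⇒ 7 + 8 (through 9). Two chlorines are put back on the ring CH2 (10), then the ring bonds C(=O)–CH and CCl2–C(chain) are cut. The parent ketene does not add usefully to unactivated alkynes, whereas 9 does, and the chlorines come off afterwards. The gain is a linear terminal alkyne. The forward cycloaddition must bond the carbonyl carbon to the terminal alkyne carbon, and the acetate must tolerate the Lewis acid set free from the metal. The dechlorination must stop at 11 without over-reduction.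

7 ⇒ 6 ⇒ 4 (through 5). The acetate C–O bond is cut, then the C2–C3 bond of 6 between the alkyne and the propargylic CH2. This leads to an acetylide and the terminal epoxide 5, which is the ring-closed form of 4. Both forward events occur at a primary carbon, so the carbinol centre is not a reacting centre. The demand is attack at CH2 only.

4 ⇒ 1 + 2 (through 3). The C3–C4 bond of 4 is cut between the CH2 next to the carbinol and the decyl chain. The stereocentre is thereby bought as 2, and the rest is an unfunctionalised alkyl halide. The forward opening must take place at the epoxide CH2 of 2 and not at C–Cl.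

14 ⇒ 12 (through 13). The two C–C π bonds of 14 are traced back to one acetal C–O bond and the C–Cl bond of 12. 14 is too volatile and too prone to polymerise to be stored, so it is made by double elimination just before use. The demand is careful cold handling of 13 and 14.

## Other disconnections considered

Alternative 1: The C6–CH2 bond and the C1–carboxyl bond are cut together, leading back to an aryne and a malonate.
- **Forward step:** a fluoride source releases 3,5-dimethoxybenzyne from 3,5-dimethoxy-2-(trimethylsilyl)phenyl triflate A1. The enolate of dimethyl malonate A2 adds at the aryne carbon remote from the flanking methoxy group. The aryl anion then attacks one ester group of A2, and fragmentation moves that ester onto the ring to give methyl 2,4-dimethoxy-6-(2-methoxy-2-oxoethyl)benzoate A3.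
- **In favour:** both ortho carbon substituents arrive in one operation, with the C1 carboxyl at the right oxidation level and position. On that point this alternative is better than the chosen plan, whose step 8 must discriminate two ortho sites. A2 is also a cheaper two-carbon partner than 14.
- **Against:** A3 has neither the C11 chain nor the stereocentre. Its aliphatic ester must be told from the benzoate, extended by an undecyl nucleophile, and the carbinol set in a separate asymmetric step. Both ring oxygens are methyl ethers, so C2 must be unmasked selectively. Whenever the secondary hydroxyl is free beside the benzoate, lactonisation threatens. A1 is itself a multistep reagent.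
- **Comparison:** in structure, A3 holds the C1 carbon that 19 lacks, but 19 holds the chain, the stereocentre and the differentiated oxygens. In mechanism, both are governed by polarisation (aryne distortion against ynol ether polarity) and are about equal in regiochemical reliability. In step economy the chosen plan is clearly shorter.

Alternative 2: Ring bonds C1–C2 and C5–C6 are cut, leading to an ynoate and a trioxygenated diene.
- **Forward step:** thermal Diels–Alder addition of benzyl (R)-5-acetoxyhexadec-2-ynoate A4 to 1,3-dimethoxy-1-(trimethylsilyloxy)buta-1,3-diene A5. The CH2 terminus of A5 bonds to the β-carbon of A4 and the ketene acetal carbon to the α-carbon. Loss of the ketal alkoxy group and of the silyl group aromatises the adduct to benzyl 6-[(R)-2-acetoxytridecyl]-2-hydroxy-4-methoxybenzoate A6.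
- **In favour:** A6 carries every ring substituent, the acetate and the carboxyl, and is one hydrogenolysis from 22. In step economy and in the C1 regiochemistry this alternative is better than the chosen plan.
- **Against:** a β-alkyl ynoate with one activating group is a weak dienophile, and A5 is a heat- and acid-sensitive silyl ketene acetal. Forcing conditions invite diene decomposition or conjugate addition without ring closure. The CH2 of A4 between the alkyne and the acetoxy carbon is open to isomerisation to an allenoate and loss of acetate.
- **Comparison:** in structure A6 is ahead of 19. In mechanism both are pericyclic, but the chosen cascade pairs an electrophilic ketene with an electron-rich alkyne, while here the reactivity of the dienophile is the open question. The whole risk sits in one step.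

Alternative 3: Ring bond C1–C6 is cut, leading to an open-chain diketo-dioxinone.
- **Forward step:** mild base converts 6-[(R)-6-(tert-butyldimethylsilyloxy)-2,4-dioxoheptadecyl]-2,2-dimethyl-1,3-dioxin-4-one A7 into 5-[(R)-2-(tert-butyldimethylsilyloxy)tridecyl]-7-hydroxy-2,2-dimethyl-1,3-benzodioxin-4-one A8. The dioxinone carbon next to the masked carboxyl adds to the distal ketone, and dehydration and enolisation follow.
- **In favour:** the conditions are the mildest of all. The carboxyl carbon and the C2 oxygen are built in, so the C1 question does not arise, which is better than the chosen plan. The only free phenol of A8 is at C4, so its methylation is unambiguous, which equals the chosen plan in oxygen differentiation at the cost of one step.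
- **Against:** A7 is a sensitive polyketone that needs several acylation steps. Its distal ketone has a β-silyloxy group that can be eliminated by the cyclisation base. After A8 the acetonide must be opened and silyl exchanged for acetyl, and a free secondary hydroxyl next to the activated dioxinone ester would lactonise. An acetate cannot be carried instead, because a β-acetoxy ketone eliminates even more readily.
- **Comparison:** in structure A8 has the full carbon skeleton, whereas 19 lacks one carbon. The mechanism is an ionic aldol condensation against a neutral thermal cascade. In step economy it is longer, because of the assembly of A7 and the protecting-group steps at the end.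

Key step: step 7

Assumption: ring atoms are numbered C1 (bearing CO2H) to C6 (bearing the chain). The side-chain oxygen is carried as the acetate of 22 from step 3 on; this changes a spectator group only and leaves the carbon skeletons of 11 and 19 untouched. The (R) descriptor of 2 carries through to the carbinol carbon of every later compound, because that carbon is never a reacting centre.

## Route

Step 1
Reactants: 1 1-bromodecane; 2 (R)-epichlorohydrin
Product: 4 (R)-1-chlorotridecan-2-ol, via decylmagnesium bromide 3 (not isolated)
Conditions: 1, Mg, THF, 25–45 °C; then CuI (10 mol %), 2, THF, −40 → −20 °C; aq NH4Cl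
Reagents that add atoms: none
Why: Grignard formation, then CuI-catalysed SN2 opening of the epoxide of 2 at its CH2 carbon, which is faster than displacement of chloride. The stereocentre is not a reacting centre and the CIP order O > CH2Cl > CH2R is kept, so (R)-2 should give (R)-4.

Step 2
Reactants: 4 (R)-1-chlorotridecan-2-ol
Product: 6 (R)-pentadec-1-yn-4-ol, via (R)-1,2-epoxytridecane 5 (not isolated)
Conditions: LiC≡CH·H2NCH2CH2NH2 (3 equiv), DMSO, 0 °C → rt; then H2O
Reagents that add atoms: lithium acetylide LiC≡CH (used as its ethylenediamine complex), [Li]C#C
Why: The first equivalent of acetylide acts as base for Williamson-type closure of the chlorohydrin to 5, which a further equivalent opens at its CH2 terminus (alkylation of an acetylide by a terminal epoxide). Both events occur at the primary carbon, so the carbinol centre stays (R).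

Step 3
Reactants: 6 (R)-pentadec-1-yn-4-ol
Product: 7 (R)-pentadec-1-yn-4-yl acetate
Conditions: Ac2O, pyridine, DMAP (cat.), CH2Cl2, 0 °C → rt
Reagents that add atoms: acetic anhydride, CC(=O)OC(C)=O
Why: DMAP-catalysed acylation of a secondary alcohol with retention at carbon. It installs the ester of the target itself, so no protecting-group exchange is needed later and the hydroxyl is never free next to the future carboxyl.

Step 4
Reactants: 7 (R)-pentadec-1-yn-4-yl acetate; 8 trichloroacetyl chloride
Product: 10 4,4-dichloro-3-[(R)-2-acetoxytridecyl]cyclobut-2-en-1-one, via dichloroketene 9 (not isolated)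
Conditions: 8 (2 equiv, added over 3 h), zinc–copper couple Zn(Cu) (3 equiv), Et2O–DME, rt
Reagents that add atoms: none
Why: Zinc dehalogenates 8 to 9, which adds to the terminal alkyne in a ketene–alkyne (2+2) cycloaddition. The ketene carbonyl carbon bonds to the unsubstituted alkyne carbon, which puts the chain on C3. DME ties up ZnCl2, and the acetate is inert to both.

Step 5
Reactants: 10 4,4-dichloro-3-[(R)-2-acetoxytridecyl]cyclobut-2-en-1-one
Product: 11 3-[(R)-2-acetoxytridecyl]cyclobut-2-en-1-one
Conditions: Zn dust (4 equiv), AcOH–TMEDA (1:1, 5 equiv each), EtOH, 0 °C → rt
Reagents that add atoms: none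
Why: Zinc-mediated reductive dechlorination of an α,α-dichloro ketone. The TMEDA/AcOH buffer is the standard guard against over-reduction and ring opening, and a near-neutral medium avoids base-induced vinylogous elimination of the acetate.

Step 6
Reactants: 12 chloroacetaldehyde dimethyl acetal
Product: 14 methoxyacetylene, via sodium methoxyacetylide 13 (not isolated)
Conditions: NaNH2 (3 equiv), liq NH3, −33 °C; NH3 evaporated under N2; cold saturated aq NaCl, −20 °C; distilled at ambient pressure into toluene at −78 °C
Reagents that add atoms: none
Why: Twofold base-induced elimination (an alkoxide, then HCl) from the α-chloro acetal, the product being held as its salt 13 until protonation. This is the classical preparation of alkoxyacetylenes. 13 is never dried and 14 is kept cold in solution and used at once.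

Step 7
Reactants: 11 3-[(R)-2-acetoxytridecyl]cyclobut-2-en-1-one; 14 methoxyacetylene
Product: 19 3-methoxy-5-[(R)-2-acetoxytridecyl]phenol, via vinylketene 15 (not isolated), via vinylcyclobutenone 16 (not isolated), via dienylketene 17 (not isolated), via cyclohexadienone 18 (not isolated)
Conditions: 14 (4 equiv, toluene solution), toluene, sealed tube, 80 °C
Reagents that add atoms: none
Why: This is the Danheiser benzannulation, a known thermal cascade of 3-alkylcyclobutenones with alkoxyacetylenes. At about 80 °C 11 opens reversibly by 4π electrocyclic cleavage of its C(=O)–CH2 bond to vinylketene 15. The ketene C=C of 15 adds to the electron-rich triple bond of 14 in a (2+2) cycloaddition to give 16: the unsubstituted, nucleophilic carbon of 14 bonds to the electrophilic ketene carbonyl carbon (ring bond C2–C3) and the methoxy-bearing carbon to the ketene α-carbon (ring bond C4–C5), which places OMe meta and not ortho to the future hydroxyl. A second 4π opening turns 16 into dienylketene 17, whose ketene carbon and terminal methylene carbon join in a thermally allowed disrotatory 6π electrocyclisation (six-membered carbocycle, ring bond C1–C2) to give 18, and enolisation delivers phenol 19. No stereocentre is created: the sp3 ring carbon of 16 is transient, and the (R) acetoxy carbon is two atoms from any reacting centre in a neutral, aprotic medium. The selectivities needed are the regiochemistry of the (2+2) step, secured by the polarisation of the ynol ether, and the preference of 15 for 14 over self-addition or acylation of 19, secured by keeping 14 in excess in a closed vessel.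

Step 8
Reactants: 19 3-methoxy-5-[(R)-2-acetoxytridecyl]phenol
Product: 21 2-hydroxy-4-methoxy-6-[(R)-2-acetoxytridecyl]benzaldehyde, via salicyl alcohol 20 (not isolated)
Conditions: MgCl2 (anhydrous, 2 equiv), Et3N (4 equiv), (CH2O)n (6 equiv), THF, 65 °C; then cold 1 M HCl
Reagents that add atoms: paraformaldehyde (as formaldehyde), C=O
Why: Casnati–Skattebøl ortho-formylation: the ArOMgCl species delivers formaldehyde to an ortho carbon through a six-membered chelate to give 20, which a second formaldehyde oxidises to 21 by hydride transfer. Delivery from magnesium excludes the position para to the hydroxyl. Of the two ortho positions, C1 is para to the methoxy group and so the more nucleophilic, which should put the formyl group next to the chain.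

Step 9
Reactants: 21 2-hydroxy-4-methoxy-6-[(R)-2-acetoxytridecyl]benzaldehyde
Product: 22 6-[(R)-2-acetoxytridecyl]-2-hydroxy-4-methoxybenzoic acid
Conditions: NaClO2 (3 equiv), NaH2PO4 (3 equiv), 2-methyl-2-butene (20 equiv), t-BuOH–H2O, 0 °C → rt; acidified to pH 3 and extracted cold
Reagents that add atoms: sodium chlorite (NaClO2), [Na+].[O-]Cl=O
Why: Pinnick (Lindgren) chlorite oxidation of an aldehyde to the acid at about pH 4, with the alkene scavenging HOCl so the activated ring is not chlorinated. Acetate and methyl ether are inert, and the secondary oxygen stays acylated, so no lactone can form.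

## Compound list

1 | 1-bromodecane | CCCCCCCCCCBr | starting material
2 | (R)-epichlorohydrin, (2R)-2-(chloromethyl)oxirane | ClC[C@H]1CO1 | starting material
3 | decylmagnesium bromide (C10H21MgBr) | CCCCCCCCCC[Mg]Br | intermediate
4 | (R)-1-chlorotridecan-2-ol | ClC[C@H](O)CCCCCCCCCCC | intermediate
5 | (R)-1,2-epoxytridecane, (2R)-2-undecyloxirane | CCCCCCCCCCC[C@@H]1CO1 | intermediate
6 | (R)-pentadec-1-yn-4-ol | C#CC[C@H](O)CCCCCCCCCCC | intermediate
7 | (R)-pentadec-1-yn-4-yl acetate | C#CC[C@H](OC(C)=O)CCCCCCCCCCC | intermediate
8 | trichloroacetyl chloride | ClC(=O)C(Cl)(Cl)Cl | starting material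
9 | dichloroketene | ClC(Cl)=C=O | intermediate
10 | 4,4-dichloro-3-[(R)-2-acetoxytridecyl]cyclobut-2-en-1-one | O=C1C=C(C[C@H](OC(C)=O)CCCCCCCCCCC)C1(Cl)Cl | intermediate
11 | 3-[(R)-2-acetoxytridecyl]cyclobut-2-en-1-one | O=C1CC(C[C@H](OC(C)=O)CCCCCCCCCCC)=C1 | intermediate
12 | chloroacetaldehyde dimethyl acetal (2-chloro-1,1-dimethoxyethane) | COC(CCl)OC | starting material
13 | sodium methoxyacetylide (NaC≡COMe) | [Na+].[C-]#COC | intermediate
14 | methoxyacetylene | COC#C | intermediate
15 | vinylketene, (5R)-5-acetoxy-3-methylidenehexadec-1-en-1-one | O=C=CC(=C)C[C@H](OC(C)=O)CCCCCCCCCCC | intermediate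
16 | vinylcyclobutenone, 4-[(4R)-4-acetoxypentadec-1-en-2-yl]-3-methoxycyclobut-2-en-1-one (both epimers at ring C4) | O=C1C=C(OC)C1C(=C)C[C@H](OC(C)=O)CCCCCCCCCCC | intermediate
17 | dienylketene, (3E,7R)-7-acetoxy-3-methoxy-5-methylideneoctadeca-1,3-dien-1-one | O=C=C\C(OC)=C/C(=C)C[C@H](OC(C)=O)CCCCCCCCCCC | intermediate
18 | cyclohexadienone, 5-[(R)-2-acetoxytridecyl]-3-methoxycyclohexa-2,4-dien-1-one | O=C1C=C(OC)C=C(C[C@H](OC(C)=O)CCCCCCCCCCC)C1 | intermediate
19 | 3-methoxy-5-[(R)-2-acetoxytridecyl]phenol | COc1cc(O)cc(C[C@H](OC(C)=O)CCCCCCCCCCC)c1 | intermediate
20 | salicyl alcohol, 2-(hydroxymethyl)-5-methoxy-3-[(R)-2-acetoxytridecyl]phenol | CCCCCCCCCCC[C@H](Cc1cc(OC)cc(O)c1CO)OC(C)=O | intermediate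
21 | 2-hydroxy-4-methoxy-6-[(R)-2-acetoxytridecyl]benzaldehyde | CCCCCCCCCCC[C@H](Cc1cc(OC)cc(O)c1C=O)OC(C)=O | intermediate
22 | 6-[(R)-2-acetoxytridecyl]-2-hydroxy-4-methoxybenzoic acid | CCCCCCCCCCC[C@H](Cc1cc(OC)cc(O)c1C(=O)O)OC(C)=O | target

## Step count and least certain steps

Total step count: 9. Longest linear sequence: 8 steps (steps 1–5 and 7–9, from 1 and 2 to 22); step 6 is a one-step side branch.

**Step 7 (key step).** The likely failure is consumption of the vinylketene by self-addition or by acylation of the product phenol when the volatile 14 escapes or polymerises. Thermal loss of acetic acid from the chain next to the enone is a second risk. The fallback gives up ring construction and sets out from 4, coming back at 19. 4 is closed with powdered NaOH in Et2O and 5 is isolated. Commercial 3-bromo-5-methoxyphenol is benzylated (benzyl bromide, K2CO3, DMF) to 1-(benzyloxy)-3-bromo-5-methoxybenzene F1. Mg in THF converts this into [3-(benzyloxy)-5-methoxyphenyl]magnesium bromide F2. CuI-catalysed opening of 5 at its CH2 carbon, followed by an aqueous NH4Cl quench, should give (R)-1-[3-(benzyloxy)-5-methoxyphenyl]tridecan-2-ol F3 with the carbinol centre untouched. Acetylation (Ac2O, pyridine, DMAP) gives (R)-1-[3-(benzyloxy)-5-methoxyphenyl]tridecan-2-yl acetate F4, and hydrogenolysis (H2, Pd/C, EtOAc) returns 19.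

**Step 8.** The likely failures are loss of the acetate by transesterification with the MeOMgCl formed in the redox step, and incomplete discrimination between C1 and C3, since both are ortho to the hydroxyl. The fallback sets out from 19 and comes back at 21. It replaces the nucleophilic formaldehyde chemistry with a Rieche formylation (Cl2CHOMe, TiCl4, CH2Cl2, 0 °C, hydrolytic work-up). This is a Lewis-acid Friedel–Crafts process in a non-nucleophilic medium that an alkyl acetate tolerates, with ortho delivery from the ArOTiCl3 species. No new compound arises on this way, which is entered as F0. The site preference rests on the same electronic bias, para to the methoxy group.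

**Step 4.** The likely failures are sluggish cycloaddition of the unactivated alkyne, polymerisation of 9, and ZnCl2-promoted degradation. The fallback sets out from 7 and comes back at 11, so it also bypasses 10 and step 5. N,N-Dimethylacetamide, Tf2O and 2,4,6-collidine in refluxing 1,2-dichloroethane generate N,N-dimethylketeniminium triflate F5 in the presence of 7. Its (2+2) cycloaddition with the alkyne should give N-{3-[(R)-2-acetoxytridecyl]cyclobut-2-en-1-ylidene}-N-methylmethanaminium triflate F6, which aqueous NaHCO3 hydrolyses to 11.

**Step 9.** The likely failures are electrophilic chlorination of the activated ring if HOCl escapes the scavenger, and decarboxylation during an over-acidic or warm work-up. The fallback sets out from 21 and comes back at 22. Acetylation of the phenol (Ac2O, pyridine) gives 2-formyl-5-methoxy-3-[(R)-2-acetoxytridecyl]phenyl acetate F7, whose ring is deactivated. The same NaClO2 oxidation gives 2-acetoxy-4-methoxy-6-[(R)-2-acetoxytridecyl]benzoic acid F8. The aryl acetate is far more labile than the secondary alkyl acetate and is removed with aqueous NaHCO3 in MeOH at 0 °C.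

## Further compounds

F1 | step 7 | 1-(benzyloxy)-3-bromo-5-methoxybenzene | COc1cc(Br)cc(OCc2ccccc2)c1
F2 | step 7 | [3-(benzyloxy)-5-methoxyphenyl]magnesium bromide | COc1cc([Mg]Br)cc(OCc2ccccc2)c1
F3 | step 7 | (R)-1-[3-(benzyloxy)-5-methoxyphenyl]tridecan-2-ol | COc1cc(OCc2ccccc2)cc(C[C@H](O)CCCCCCCCCCC)c1
F4 | step 7 | (R)-1-[3-(benzyloxy)-5-methoxyphenyl]tridecan-2-yl acetate | COc1cc(OCc2ccccc2)cc(C[C@H](OC(C)=O)CCCCCCCCCCC)c1
F0 | step 8 | none | none
F5 | step 4 | N,N-dimethylketeniminium triflate | C=C=[N+](C)C.[O-]S(=O)(=O)C(F)(F)F
F6 | step 4 | N-{3-[(R)-2-acetoxytridecyl]cyclobut-2-en-1-ylidene}-N-methylmethanaminium triflate | C[N+](C)=C1CC(C[C@H](OC(C)=O)CCCCCCCCCCC)=C1.[O-]S(=O)(=O)C(F)(F)F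
F7 | step 9 | 2-formyl-5-methoxy-3-[(R)-2-acetoxytridecyl]phenyl acetate | CCCCCCCCCCC[C@H](Cc1cc(OC)cc(OC(C)=O)c1C=O)OC(C)=O
F8 | step 9 | 2-acetoxy-4-methoxy-6-[(R)-2-acetoxytridecyl]benzoic acid | CCCCCCCCCCC[C@H](Cc1cc(OC)cc(OC(C)=O)c1C(=O)O)OC(C)=O
A1 | alternative 1 | 3,5-dimethoxy-2-(trimethylsilyl)phenyl trifluoromethanesulfonate | COc1cc(OC)c([Si](C)(C)C)c(OS(=O)(=O)C(F)(F)F)c1
A2 | alternative 1 | dimethyl malonate | COC(=O)CC(=O)OC
A3 | alternative 1 | methyl 2,4-dimethoxy-6-(2-methoxy-2-oxoethyl)benzoate | COC(=O)Cc1cc(OC)cc(OC)c1C(=O)OC
A4 | alternative 2 | benzyl (R)-5-acetoxyhexadec-2-ynoate | CCCCCCCCCCC[C@H](CC#CC(=O)OCc1ccccc1)OC(C)=O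
A5 | alternative 2 | 1,3-dimethoxy-1-(trimethylsilyloxy)buta-1,3-diene | COC(=C)C=C(OC)O[Si](C)(C)C
A6 | alternative 2 | benzyl 6-[(R)-2-acetoxytridecyl]-2-hydroxy-4-methoxybenzoate | CCCCCCCCCCC[C@H](Cc1cc(OC)cc(O)c1C(=O)OCc1ccccc1)OC(C)=O
A7 | alternative 3 | 6-[(R)-6-(tert-butyldimethylsilyloxy)-2,4-dioxoheptadecyl]-2,2-dimethyl-1,3-dioxin-4-one | CC1(C)OC(=O)C=C(CC(=O)CC(=O)C[C@H](O[Si](C)(C)C(C)(C)C)CCCCCCCCCCC)O1
A8 | alternative 3 | 5-[(R)-2-(tert-butyldimethylsilyloxy)tridecyl]-7-hydroxy-2,2-dimethyl-1,3-benzodioxin-4-one | CC1(C)OC(=O)c2c(C[C@H](O[Si](C)(C)C(C)(C)C)CCCCCCCCCCC)cc(O)cc2O1
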